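Time works against L: the reading comes at 90 min, and L made early has that long to fade. A simulation fed wrong ages gives wrong answers, so the life of L is worth reading from the flasks first.

all flasks: G 0.050 M; Z 0.35 mol%

| run | E | remark | time |
|---|---|---|---|
| violet | 0.47 equiv | run made earlier |  |
| grey | 3.9 equiv | run made earlier |  |
| eta | 0.400 equiv |  | 1.5 h |
| epsilon | 0.800 equiv |  | 1.5 h |
| delta | 1.50 equiv |  | 1.5 h |
| beta | 3.00 equiv |  | 1.5 h |

| run | time / min | L / % | G / % |
|---|---|---|---|
| violet | 15.0 | 33.5 | 55.4 |
| violet | 30.0 | 37.8 | 48.4 |
| violet | 50.0 | 33.4 | 47.5 |
| violet | 60.0 | 32.3 | 46.9 |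
| violet | 80.0 | 27.8 | 47.3 |
| violet | 90.0 | 25.0 | 47.9 |
| grey | 15.0 | 87.5 | 0.2 |
| grey | 30.0 | 75.6 | 0.1 |
| grey | 50.0 | 61.6 | 0.3 |
| grey | 60.0 | 56.6 | 0 |
| grey | 80.0 | 46.3 | 0 |
| grey | 90.0 | 42.2 | 0.4 |

(standard deviation of a reading: 0.5 percentage points)

* amount of L at the end, in percent of the G charged for eta, epsilon, delta, beta, in this order
* the course of these numbers from the first flask to the last (rises, then falls / falls all the way / hardly changes / falls, then rises / rises all the way)

- a reading or a percentage of L counts all its forms, free or not
- "hardly changes" means that all values lie within two and a half points (for a concentration: within two and a half percent of the largest)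
- a reading of G is of its free form alone

In the grey run G stands at 0.2% by 15.0 min, so little more L can form, and L falls from 87.5% to 42.2% by 90.0 min. The time between those readings, divided by the natural logarithm of their ratio, is the life of L: 103 min, a reading with its scatter. The end amount is then reckoned as a ceiling, the fraction of the charge that the limiting reagent allows, shrunk by the exponential of minus age over life. A full charge aged for the whole time keeps 41.7%.

Now turn the question round. For the row to fall from eta to epsilon, where the ceiling doubles, the L in epsilon would have to be older by 71.3 min. That is more than the 30.0 min by which violet, short of E, has reached its highest reading. From epsilon to delta the ceiling gain is cancelled by 23.0 min of extra age, a quarter of the time. Delta and beta share one ceiling, so this reckoning separates them by age, and more E forms L sooner: grey has 0.2% of G at 15.0 min, violet 55.4%. A rise at that end is therefore not expected.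

The forecast gave 22%, 41.5%, 45% and 43%, a row that rises, then falls, on the ground that “extra E only makes L earlier, so it decays longer”.

The flasks give 22.0%, 40.6%, 45.7% and 43.2%: the row rises, then falls, turning at 1.1 equiv.

    G + E + Z → L + Z, rate k1*[G]*[E]*[Z]/(1 + ([G]/sat1)) (0.0620 M, k = 440 M⁻² s⁻¹)
    L ⇌ Q (K = 12.0, k = 1.70 × 10⁻⁴ s⁻¹)
    G + L ⇌ J, settled at all times (K = 11.0 M⁻¹)

In beta the turning of L into Q is the main reason for the loss: without that step the flask holds 100% at the end, not 43.2%. Against the life of L, that loss is worth an age of 86.4 min. In eta the same step is part of the story, taking 40.0% down to 22.0%. That is worth an age of 61.6 min, less than in beta.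

The numbers in the tables were generated by integration for substances that don't exist.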